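At 40 °C a J in a flask holding the whole charge of Z goes to G at 0.48 s⁻¹, faster than Z takes it up, at 0.0510 s⁻¹.

    Z + J ⇌ Z.J (K1 = 580 L mol⁻¹, k1 = 17 L mol⁻¹ s⁻¹, Ea1 = 42.0 kJ mol⁻¹, ΔH1 = −17.0 kJ mol⁻¹)
    J → G (k2 = 0.48 s⁻¹, Ea2 = 72.0 kJ mol⁻¹)
    2 E → E2 (k3 = 3.6 L mol⁻¹ s⁻¹, Ea3 = 45.0 kJ mol⁻¹)
    L + E ⇌ Q + J, settled at all times (K4 = 1.7, ΔH4 = −35.0 kJ mol⁻¹)
    (constants at 40 °C)

| flask | L | E | Z | temperature | time | remark |
|---|---|---|---|---|---|---|
| Tuesday's | 2.0 mM | 1.40 mM (fed, over 30 s) | 3.00 mM | 40 °C | 40 s | all else is in the flask from the start; the feed brings no volume worth counting |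
| Monday's | 2.0 mM | 1.40 mM | 3.00 mM (fed, over 8.0 s) | 40 °C | 40 s | all else is in the flask from the start; the feed brings no volume worth counting |
| Thursday's | 2.0 mM | 1.40 mM | 3.00 mM (fed, over 30 s) |  | 40 s | the addition at 10 °C, then warmed to 40 °C; the feed brings no volume worth counting |
| Wednesday's | 2.0 mM | 1.40 mM | 3.00 mM |  | 40 s | everything together at the start at 10 °C, warmed to 40 °C at 30 s |
| Saturday's | 2.0 mM | 1.40 mM | 3.00 mM (fed, over 30 s) | 40 °C | 40 s | all else is in the flask from the start; the feed brings no volume worth counting |

1. the flask with the highest amount of Z.J, in percent of the L charged ("all alike" if they lie within 1.5 percentage points) (Tuesday's / Monday's / Thursday's / Wednesday's / Saturday's / all alike)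
2. final Z.J, as a percentage of the L charged, in Tuesday's
3. final Z.J, as a percentage of the L charged, in Monday's
4. final Z.J, as a percentage of the L charged, in Thursday's
5. final Z.J, as a percentage of the L charged, in Wednesday's
6. final Z.J, as a percentage of the L charged, in Saturday's

- two of one species on the left: rate k times its square, two consumed each time
- constants are those at 40 °C; use the activation energies and enthalpies for any other temperature

I turn the question round and ask what the numbers would have to be for Z.J, not G, to take the larger part of J. E is the limiting reagent, charged below L and Z, and each E makes one J, so J can amount to 70.0% of the L charged. Where Z is in from the start I take capture as pseudo-first-order in J, with Z's fraction of its charge setting the rate.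

With the whole charge at 40 °C I reckon 9.60% for the capture share, the part of a J that Z takes before G does, which is the selectivity factor written as a share. For Z to outrun G it would have to stand at 9.41 times its charge. The loss to G has the higher activation energy, so at 10 °C that figure drops to 2.78 and the share rises to 26.5%, still below 0.5. At these shares the J that Z takes uses 4.48% and 12.4% of Z's charge, so I keep Z's fraction near one. Multiplied by the reach of J, these shares give ceilings of 6.72% and 18.6% of the L charged. They are ceilings because Z.J returns to Z and J with a half-life of 23.6 s at 40 °C, shorter than the run.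

So I put Wednesday's first. A steady feed averages half the charge, which at 10 °C gives 15.2%, more than the whole charge at 40 °C, so Thursday's goes above Tuesday's. Last come Monday's and then Saturday's, where E is in from the start and J's half-life toward G, 1.44 s, is shorter than the quick feed of 8.0 s.

The forecast names Wednesday's, with 9.4%, 5.6%, 3.4%, 1.1% and 0.5% for Wednesday's, Thursday's, Tuesday's, Monday's and Saturday's, on the ground that "Cold favours capture".

The simulation puts Wednesday's highest, with 9.57%, then 5.95% in Thursday's, 3.68% in Tuesday's, 1.09% in Monday's and 0.370% in Saturday's, the order I reckoned. In Wednesday's, Z stood at 93.6% of its charge after 40.0 s, and Z.J made up 14.4% of Z.J and G together, below the share of 26.5%. In Tuesday's, Z.J made up 6.61% of that pair when the feed ended, below 9.60%, and then, as E fell to 1.02% of its charge, Z.J went from 4.06% to 3.68% of the L charged.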